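**Plan**

1. Rings are lettered A–H from the 2,4,6-trihydroxyphenoxy end, and position 1 of each ring carries the ether oxygen that points toward ring A.
2. Retrosynthesis first cuts all twenty alkyl ethers of a per-O-alkyl octamer, then opens ring D across D2–D3 and D1–D6. This is possible because ring D is a 1,3,4,5-tetraoxygenated benzene (D1–O to ring C, D4–O to ring E, hydroxyls on D3 and D5, CH at D2 and D6), the pattern that a 3-alkoxy-4-aryloxycyclobutenone and an aryloxyacetylene deliver.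
3. The A-B-C ethynyl ether is cut at its O–C(sp) bond and then at the B4–O–C1 and A–O–B1 bonds. The E-F-G-H cyclobutenone is cut into an aryloxyketene plus ethoxyacetylene and then at the E6–O–F1, F4–O–G1 and G6–O–H1 bonds.
4. Forward, each arm grows one ring at a time (A→B→C and H→G→F→E) by CuI-catalysed coupling of a phenol with a bromobenzaldehyde, followed by Baeyer–Villiger unmasking of the next phenol, so no protecting-group steps are needed.
5. The two arms are then joined by the benzannulation that creates ring D as the last ring, and BBr3 removes all alkyl groups.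
6. The target has no stereocentre; the only one on the way (C4 of the cyclobutenone) is racemic and is erased when it becomes aromatic D4.

Key step: step 16

Assumption (remark on the chemistry): bromides 2, 6, 19 and 23 are taken as catalogue compounds, and cyclobutenone 34 is used as the racemate.

Abbreviations: Ar3 = 6-[2,6-dimethoxy-4-(2,4,6-trimethoxyphenoxy)phenoxy]-2,3,4-trimethoxyphenyl (rings A-B-C, bonded through C6). Ar4 = 2-{3,5-dimethoxy-4-[3,4,5-trimethoxy-2-(3,4,5-trimethoxyphenoxy)phenoxy]phenoxy}-3,4,5-trimethoxyphenyl (rings E-F-G-H, bonded through E1).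

**Route**

Step 1
Reactants: 1 2,4,6-trimethoxyphenol; 2 4-bromo-2,6-dimethoxybenzaldehyde
Product: 3 2,6-dimethoxy-4-(2,4,6-trimethoxyphenoxy)benzaldehyde
Conditions: CuI (10 mol%), picolinic acid (20 mol%), K3PO4, DMSO, 90 °C, argon
Reagents that add atoms: none
Why: The CuI/picolinic acid Ullmann-type C–O coupling tolerates phenoxides flanked by two methoxy groups, and the bromide of 2 is unhindered and activated by its para formyl group, so the A–O–B1 bond should form without harm to the aldehyde.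

Step 2
Reactants: 3 2,6-dimethoxy-4-(2,4,6-trimethoxyphenoxy)benzaldehyde
Product: 5 2,6-dimethoxy-4-(2,4,6-trimethoxyphenoxy)phenol, via aryl formate 4 (not isolated)
Conditions: mCPBA, CH2Cl2, 0 °C to rt; then Et3N, MeOH, rt
Reagents that add atoms: 3-chloroperoxybenzoic acid (mCPBA), OOC(=O)c1cccc(Cl)c1
Why: Baeyer–Villiger oxidation of a benzaldehyde flanked by two methoxy groups should proceed with aryl migration in the Criegee adduct (Dakin-type outcome), and mild methanolysis of formate 4 frees the B4 hydroxyl.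

Step 3
Reactants: 6 5-bromo-1,2,3-trimethoxybenzene
Product: 8 6-bromo-2,3,4-trimethoxybenzaldehyde, via chloro(methoxy)methyl arene 7 (not isolated)
Conditions: Cl2CHOMe, TiCl4, CH2Cl2, 0 °C; then H2O
Reagents that add atoms: dichloromethyl methyl ether, COC(Cl)Cl; water, O
Why: Rieche formylation can only occur at the two equivalent open positions, each ortho and para to methoxy groups, so a single bromo aldehyde with the formyl group next to bromine should result after hydrolysis of 7.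

Step 4
Reactants: 5 2,6-dimethoxy-4-(2,4,6-trimethoxyphenoxy)phenol; 8 6-bromo-2,3,4-trimethoxybenzaldehyde
Product: 9 6-[2,6-dimethoxy-4-(2,4,6-trimethoxyphenoxy)phenoxy]-2,3,4-trimethoxybenzaldehyde (Ar3–CHO)
Conditions: CuI (10 mol%), picolinic acid (20 mol%), K3PO4, DMSO, 90 °C, argon
Reagents that add atoms: none
Why: In this Ullmann-type C–O coupling the hindered but electron-rich phenoxide of 5 meets a bromide with only one ortho substituent, a formyl group that assists copper insertion, which forms the B4–O–C1 bond.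

Step 5
Reactants: 9 Ar3–CHO
Product: 11 6-[2,6-dimethoxy-4-(2,4,6-trimethoxyphenoxy)phenoxy]-2,3,4-trimethoxyphenol (Ar3–OH), via aryl formate 10 (not isolated)
Conditions: mCPBA, CH2Cl2, 0 °C to rt; then Et3N, MeOH, rt
Reagents that add atoms: 3-chloroperoxybenzoic acid (mCPBA), OOC(=O)c1cccc(Cl)c1
Why: Baeyer–Villiger oxidation again converts the electron-rich aldehyde (ortho methoxy, ortho aryloxy, para methoxy) into its formate by aryl migration, and methanolysis gives the C6 phenol.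

Step 6
Reactants: 11 Ar3–OH; 12 trichloroethylene
Product: 14 Ar3 (E)-1,2-dichlorovinyl ether, via dichloroacetylene 13 (not isolated)
Conditions: K2CO3, DMF, 70 °C
Reagents that add atoms: none
Why: K2CO3 eliminates HCl from trichloroethylene to dichloroacetylene 13, to which the phenoxide adds in anti fashion, the standard nucleophilic vinylation that gives E-1,2-dichlorovinyl ethers of phenols.

Step 7
Reactants: 14 Ar3 (E)-1,2-dichlorovinyl ether
Product: 17 Ar3 ethynyl ether (Ar3–O–C≡CH), via chloroethynyl ether 15 (not isolated), via lithium acetylide 16 (not isolated)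
Conditions: n-BuLi (2.5 equiv), THF, −78 to −40 °C; then H2O, −78 to 0 °C
Reagents that add atoms: none
Why: n-BuLi dehydrochlorinates 14 to chloroalkyne 15 and then exchanges chlorine for lithium, the established dichlorovinyl ether route to ynol ethers, and protonation of acetylide 16 gives the terminal ynol ether, which is used at once.

Step 8
Reactants: 18 3,4,5-trimethoxyphenol; 19 2-bromo-3,4,5-trimethoxybenzaldehyde
Product: 20 3,4,5-trimethoxy-2-(3,4,5-trimethoxyphenoxy)benzaldehyde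
Conditions: CuI (10 mol%), picolinic acid (20 mol%), K3PO4, DMSO, 100 °C, argon
Reagents that add atoms: none
Why: Ullmann-type C–O coupling of an unhindered phenol with a bromide activated by its ortho formyl group should overcome the hindrance of the flanking methoxy group and forms the G6–O–H1 bond.

Step 9
Reactants: 20 3,4,5-trimethoxy-2-(3,4,5-trimethoxyphenoxy)benzaldehyde
Product: 22 3,4,5-trimethoxy-2-(3,4,5-trimethoxyphenoxy)phenol, via aryl formate 21 (not isolated)
Conditions: mCPBA, CH2Cl2, 0 °C to rt; then Et3N, MeOH, rt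
Reagents that add atoms: 3-chloroperoxybenzoic acid (mCPBA), OOC(=O)c1cccc(Cl)c1
Why: Baeyer–Villiger oxidation with aryl migration (ortho aryloxy and para methoxy groups raise the migratory aptitude) followed by formate methanolysis unmasks the G1 hydroxyl.

Step 10
Reactants: 22 3,4,5-trimethoxy-2-(3,4,5-trimethoxyphenoxy)phenol; 23 4-bromo-3,5-dimethoxybenzaldehyde
Product: 24 3,5-dimethoxy-4-[3,4,5-trimethoxy-2-(3,4,5-trimethoxyphenoxy)phenoxy]benzaldehyde
Conditions: CuI (20 mol%), picolinic acid (40 mol%), K3PO4, DMSO, 110 °C, argon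
Reagents that add atoms: none
Why: This Ullmann-type C–O coupling pairs an electron-rich phenoxide with a bromide activated by a para formyl group, the favourable electronic match, and higher catalyst loading and temperature are chosen because the bromide is flanked by two methoxy groups.

Step 11
Reactants: 24 3,5-dimethoxy-4-[3,4,5-trimethoxy-2-(3,4,5-trimethoxyphenoxy)phenoxy]benzaldehyde
Product: 26 3,5-dimethoxy-4-[3,4,5-trimethoxy-2-(3,4,5-trimethoxyphenoxy)phenoxy]phenol, via aryl formate 25 (not isolated)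
Conditions: mCPBA, CH2Cl2, 0 °C to rt; then Et3N, MeOH, rt
Reagents that add atoms: 3-chloroperoxybenzoic acid (mCPBA), OOC(=O)c1cccc(Cl)c1
Why: Baeyer–Villiger oxidation of this 4-aryloxy-3,5-dimethoxybenzaldehyde follows the known behaviour of 3,4,5-trialkoxybenzaldehydes (aryl migration promoted by the para oxygen), and methanolysis gives the unhindered F1 phenol.

Step 12
Reactants: 26 3,5-dimethoxy-4-[3,4,5-trimethoxy-2-(3,4,5-trimethoxyphenoxy)phenoxy]phenol; 19 2-bromo-3,4,5-trimethoxybenzaldehyde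
Product: 27 2-{3,5-dimethoxy-4-[3,4,5-trimethoxy-2-(3,4,5-trimethoxyphenoxy)phenoxy]phenoxy}-3,4,5-trimethoxybenzaldehyde (Ar4–CHO)
Conditions: CuI (10 mol%), picolinic acid (20 mol%), K3PO4, DMSO, 100 °C, argon
Reagents that add atoms: none
Why: The same Ullmann-type C–O coupling as in step 8, now with the unhindered F1 phenoxide, forms the E6–O–F1 bond and brings in ring E with its latent E1 hydroxyl.

Step 13
Reactants: 27 Ar4–CHO
Product: 29 2-{3,5-dimethoxy-4-[3,4,5-trimethoxy-2-(3,4,5-trimethoxyphenoxy)phenoxy]phenoxy}-3,4,5-trimethoxyphenol (Ar4–OH), via aryl formate 28 (not isolated)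
Conditions: mCPBA, CH2Cl2, 0 °C to rt; then Et3N, MeOH, rt
Reagents that add atoms: 3-chloroperoxybenzoic acid (mCPBA), OOC(=O)c1cccc(Cl)c1
Why: Baeyer–Villiger oxidation and formate methanolysis as in step 9 give the E1 phenol of the tetramer.

Step 14
Reactants: 29 Ar4–OH
Product: 30 (Ar4-oxy)acetic acid
Conditions: NaH (2.5 equiv), BrCH2CO2H, THF, 0 °C to 60 °C; then 1 M HCl
Reagents that add atoms: bromoacetic acid, OC(=O)CBr
Why: Williamson etherification, in which the sodium phenoxide displaces bromide from sodium bromoacetate formed in the same flask, places the E1 oxygen on an sp3 carbon and gives the aryloxyacetic acid after acidification.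

Step 15
Reactants: 30 (Ar4-oxy)acetic acid; 31 ethoxyacetylene
Product: 34 (±)-3-ethoxy-4-(Ar4-oxy)cyclobut-2-en-1-one, via acyl chloride 32 (not isolated), via aryloxyketene 33 (not isolated)
Conditions: (COCl)2, DMF (cat.), CH2Cl2, 0 °C to rt, evaporate; then 31 (3 equiv), Et3N (slow addition), CH2Cl2, 0 °C to rt
Reagents that add atoms: none
Why: Dehydrochlorination of acyl chloride 32 by Et3N gives aryloxyketene 33, which undergoes the known ketene–ynol ether [2+2] cycloaddition, the nucleophilic terminal alkyne carbon bonding to the ketene carbonyl carbon, so the 3-ethoxy-4-aryloxycyclobutenone forms as a racemate whose single stereocentre is of no consequence.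

Step 16
Reactants: 34 (±)-3-ethoxy-4-(Ar4-oxy)cyclobut-2-en-1-one; 17 Ar3 ethynyl ether
Product: 39 5-(Ar3-oxy)-3-ethoxy-2-(Ar4-oxy)phenol, via vinylketene 35 (not isolated), via vinylcyclobutenone 36 (not isolated), via dienylketene 37 (not isolated), via cyclohexadienone 38 (not isolated)
Conditions: 17 (1.5 equiv), toluene, 110 °C, sealed tube, argon
Reagents that add atoms: none
Why: Danheiser benzannulation: thermal 4π-electrocyclic opening of 34 (the aryloxy group turning outward) gives vinylketene 35, whose ketene C=C adds [2+2] to the electron-rich alkyne of 17 to give 36, and 4π opening of 36 to dienylketene 37, 6π closure to 38 and tautomerisation give phenol 39. The closest precedent is the benzannulation of cyclobutenone-derived vinylketenes with alkoxyacetylenes to 5-substituted resorcinol monoethers, here with an aryloxyacetylene as the ynol ether. Ring D is closed by thermal disrotatory 6π electrocyclisation of 37, which re-forms the D3–D4 bond after the [2+2] step has made the new D2–D3 and D1–D6 bonds. No stereocentre is created, and the racemic centre of 34 becomes aromatic D4. The one selectivity needed is regiochemical, the ring C oxygen at D1 meta to the new D3 hydroxyl, and the polarisation of the ynol ether secures it: its unsubstituted nucleophilic carbon bonds to the ketene carbonyl carbon and its oxygen-bearing carbon to the ketene alpha carbon. The aryl ynol ether has no beta hydrogen and so cannot lose ketene by a retro-ene path, and its excess should intercept 35 before it dimerises.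

Step 17
Reactants: 39 5-(Ar3-oxy)-3-ethoxy-2-(Ar4-oxy)phenol
Product: 40 CNP0206369.0 (the octamer with all twenty-one hydroxyls free)
Conditions: BBr3 (excess), CH2Cl2, −78 °C to rt; then H2O, 0 °C; isolation under argon
Reagents that add atoms: none
Why: BBr3 cleaves aryl methyl and ethyl ethers by Lewis acid complexation and bromide attack at the alkyl carbon while diaryl ether bonds are inert, so global dealkylation should free the twenty remaining hydroxyls of the target.

**Compound list**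

1 | 2,4,6-trimethoxyphenol | COc1cc(OC)c(O)c(OC)c1 | starting material
2 | 4-bromo-2,6-dimethoxybenzaldehyde | COc1cc(Br)cc(OC)c1C=O | starting material
3 | 2,6-dimethoxy-4-(2,4,6-trimethoxyphenoxy)benzaldehyde | COc1cc(OC)c(Oc2cc(OC)c(C=O)c(OC)c2)c(OC)c1 | intermediate
4 | 2,6-dimethoxy-4-(2,4,6-trimethoxyphenoxy)phenyl formate | COc1cc(OC)c(Oc2cc(OC)c(OC=O)c(OC)c2)c(OC)c1 | intermediate
5 | 2,6-dimethoxy-4-(2,4,6-trimethoxyphenoxy)phenol | COc1cc(OC)c(Oc2cc(OC)c(O)c(OC)c2)c(OC)c1 | intermediate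
6 | 5-bromo-1,2,3-trimethoxybenzene | COc1cc(Br)cc(OC)c1OC | starting material
7 | 1-bromo-2-[chloro(methoxy)methyl]-3,4,5-trimethoxybenzene | COc1cc(Br)c(C(Cl)OC)c(OC)c1OC | intermediate
8 | 6-bromo-2,3,4-trimethoxybenzaldehyde | COc1cc(Br)c(C=O)c(OC)c1OC | intermediate
9 | Ar3–CHO, 6-[2,6-dimethoxy-4-(2,4,6-trimethoxyphenoxy)phenoxy]-2,3,4-trimethoxybenzaldehyde | COc1cc(OC)c(Oc2cc(OC)c(Oc3cc(OC)c(OC)c(OC)c3C=O)c(OC)c2)c(OC)c1 | intermediate
10 | Ar3 formate | COc1cc(OC)c(Oc2cc(OC)c(Oc3cc(OC)c(OC)c(OC)c3OC=O)c(OC)c2)c(OC)c1 | intermediate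
11 | Ar3–OH, 6-[2,6-dimethoxy-4-(2,4,6-trimethoxyphenoxy)phenoxy]-2,3,4-trimethoxyphenol | COc1cc(OC)c(Oc2cc(OC)c(Oc3cc(OC)c(OC)c(OC)c3O)c(OC)c2)c(OC)c1 | intermediate
12 | trichloroethylene | ClC=C(Cl)Cl | starting material
13 | dichloroacetylene | ClC#CCl | intermediate
14 | Ar3 (E)-1,2-dichlorovinyl ether | COc1cc(OC)c(Oc2cc(OC)c(Oc3cc(OC)c(OC)c(OC)c3O/C(Cl)=C\Cl)c(OC)c2)c(OC)c1 | intermediate
15 | Ar3 chloroethynyl ether | COc1cc(OC)c(Oc2cc(OC)c(Oc3cc(OC)c(OC)c(OC)c3OC#CCl)c(OC)c2)c(OC)c1 | intermediate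
16 | lithium (Ar3-oxy)acetylide | COc1cc(OC)c(Oc2cc(OC)c(Oc3cc(OC)c(OC)c(OC)c3OC#C[Li])c(OC)c2)c(OC)c1 | intermediate
17 | Ar3 ethynyl ether | COc1cc(OC)c(Oc2cc(OC)c(Oc3cc(OC)c(OC)c(OC)c3OC#C)c(OC)c2)c(OC)c1 | intermediate
18 | 3,4,5-trimethoxyphenol | COc1cc(O)cc(OC)c1OC | starting material
19 | 2-bromo-3,4,5-trimethoxybenzaldehyde | COc1cc(C=O)c(Br)c(OC)c1OC | starting material
20 | 3,4,5-trimethoxy-2-(3,4,5-trimethoxyphenoxy)benzaldehyde | O=Cc1cc(OC)c(OC)c(OC)c1Oc1cc(OC)c(OC)c(OC)c1 | intermediate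
21 | 3,4,5-trimethoxy-2-(3,4,5-trimethoxyphenoxy)phenyl formate | O=COc1cc(OC)c(OC)c(OC)c1Oc1cc(OC)c(OC)c(OC)c1 | intermediate
22 | 3,4,5-trimethoxy-2-(3,4,5-trimethoxyphenoxy)phenol | Oc1cc(OC)c(OC)c(OC)c1Oc1cc(OC)c(OC)c(OC)c1 | intermediate
23 | 4-bromo-3,5-dimethoxybenzaldehyde | COc1cc(C=O)cc(OC)c1Br | starting material
24 | 3,5-dimethoxy-4-[3,4,5-trimethoxy-2-(3,4,5-trimethoxyphenoxy)phenoxy]benzaldehyde | O=Cc1cc(OC)c(Oc2cc(OC)c(OC)c(OC)c2Oc2cc(OC)c(OC)c(OC)c2)c(OC)c1 | intermediate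
25 | formate of 26 | O=COc1cc(OC)c(Oc2cc(OC)c(OC)c(OC)c2Oc2cc(OC)c(OC)c(OC)c2)c(OC)c1 | intermediate
26 | 3,5-dimethoxy-4-[3,4,5-trimethoxy-2-(3,4,5-trimethoxyphenoxy)phenoxy]phenol | Oc1cc(OC)c(Oc2cc(OC)c(OC)c(OC)c2Oc2cc(OC)c(OC)c(OC)c2)c(OC)c1 | intermediate
27 | Ar4–CHO | O=Cc1cc(OC)c(OC)c(OC)c1Oc1cc(OC)c(Oc2cc(OC)c(OC)c(OC)c2Oc2cc(OC)c(OC)c(OC)c2)c(OC)c1 | intermediate
28 | Ar4 formate | O=COc1cc(OC)c(OC)c(OC)c1Oc1cc(OC)c(Oc2cc(OC)c(OC)c(OC)c2Oc2cc(OC)c(OC)c(OC)c2)c(OC)c1 | intermediate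
29 | Ar4–OH | Oc1cc(OC)c(OC)c(OC)c1Oc1cc(OC)c(Oc2cc(OC)c(OC)c(OC)c2Oc2cc(OC)c(OC)c(OC)c2)c(OC)c1 | intermediate
30 | (Ar4-oxy)acetic acid | OC(=O)COc1cc(OC)c(OC)c(OC)c1Oc1cc(OC)c(Oc2cc(OC)c(OC)c(OC)c2Oc2cc(OC)c(OC)c(OC)c2)c(OC)c1 | intermediate
31 | ethoxyacetylene | CCOC#C | starting material
32 | (Ar4-oxy)acetyl chloride | O=C(Cl)COc1cc(OC)c(OC)c(OC)c1Oc1cc(OC)c(Oc2cc(OC)c(OC)c(OC)c2Oc2cc(OC)c(OC)c(OC)c2)c(OC)c1 | intermediate
33 | (Ar4-oxy)ketene | O=C=COc1cc(OC)c(OC)c(OC)c1Oc1cc(OC)c(Oc2cc(OC)c(OC)c(OC)c2Oc2cc(OC)c(OC)c(OC)c2)c(OC)c1 | intermediate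
34 | (±)-3-ethoxy-4-(Ar4-oxy)cyclobut-2-en-1-one | CCOC1=CC(=O)C1Oc1cc(OC)c(OC)c(OC)c1Oc1cc(OC)c(Oc2cc(OC)c(OC)c(OC)c2Oc2cc(OC)c(OC)c(OC)c2)c(OC)c1 | intermediate
35 | (Z)-3-ethoxy-4-(Ar4-oxy)buta-1,3-dien-1-one | O=C=C/C(OCC)=C/Oc1cc(OC)c(OC)c(OC)c1Oc1cc(OC)c(Oc2cc(OC)c(OC)c(OC)c2Oc2cc(OC)c(OC)c(OC)c2)c(OC)c1 | intermediate
36 | 3-(Ar3-oxy)-4-[(Z)-1-ethoxy-2-(Ar4-oxy)ethenyl]cyclobut-2-en-1-one (racemic) | O=C1C=C(Oc2c(Oc3c(OC)cc(Oc4c(OC)cc(OC)cc4OC)cc3OC)cc(OC)c(OC)c2OC)C1/C(OCC)=C/Oc1cc(OC)c(OC)c(OC)c1Oc1cc(OC)c(Oc2cc(OC)c(OC)c(OC)c2Oc2cc(OC)c(OC)c(OC)c2)c(OC)c1 | intermediate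
37 | (3E,5Z)-3-(Ar3-oxy)-5-ethoxy-6-(Ar4-oxy)hexa-1,3,5-trien-1-one | O=C=C/C(Oc1c(Oc2c(OC)cc(Oc3c(OC)cc(OC)cc3OC)cc2OC)cc(OC)c(OC)c1OC)=C\C(OCC)=C\Oc1cc(OC)c(OC)c(OC)c1Oc1cc(OC)c(Oc2cc(OC)c(OC)c(OC)c2Oc2cc(OC)c(OC)c(OC)c2)c(OC)c1 | intermediate
38 | 3-(Ar3-oxy)-5-ethoxy-6-(Ar4-oxy)cyclohexa-2,4-dien-1-one (racemic) | O=C1C=C(Oc2c(Oc3c(OC)cc(Oc4c(OC)cc(OC)cc4OC)cc3OC)cc(OC)c(OC)c2OC)C=C(OCC)C1Oc1cc(OC)c(OC)c(OC)c1Oc1cc(OC)c(Oc2cc(OC)c(OC)c(OC)c2Oc2cc(OC)c(OC)c(OC)c2)c(OC)c1 | intermediate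
39 | 5-(Ar3-oxy)-3-ethoxy-2-(Ar4-oxy)phenol (octamer, D3 hydroxyl free, D5 ethoxy, all else methylated) | COc1cc(OC)c(Oc2cc(OC)c(Oc3cc(OC)c(OC)c(OC)c3Oc3cc(O)c(Oc4cc(OC)c(OC)c(OC)c4Oc4cc(OC)c(Oc5cc(OC)c(OC)c(OC)c5Oc5cc(OC)c(OC)c(OC)c5)c(OC)c4)c(OCC)c3)c(OC)c2)c(OC)c1 | intermediate
40 | CNP0206369.0 | Oc1cc(O)c(Oc2cc(O)c(Oc3cc(O)c(O)c(O)c3Oc3cc(O)c(Oc4cc(O)c(O)c(O)c4Oc4cc(O)c(Oc5cc(O)c(O)c(O)c5Oc5cc(O)c(O)c(O)c5)c(O)c4)c(O)c3)c(O)c2)c(O)c1 | target

**Count and risks**

Total step count: 17. Longest linear sequence: 10 steps (steps 8 to 17, from 18 to 40).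

Steps most likely to fail:

1. Step 16. The terminal aryloxyacetylene may oligomerise at the temperature needed to open the cyclobutenone, or the vinylketene may dimerise or acylate the product phenol before it is intercepted. The fallback sets out from 14: after the n-BuLi treatment, acetylide 16 is trapped with Me3SiCl instead of water to give the storable Ar3 (trimethylsilyl)ethynyl ether F1. Heating F1 with 34 in toluene at 110 to 130 °C should give, with the same regiochemistry (the silicon-bearing carbon remains the nucleophilic one), 5-(Ar3-oxy)-3-ethoxy-2-(Ar4-oxy)-6-(trimethylsilyl)phenol F2. Protodesilylation of this electron-rich aryl silane with CF3CO2H in CH2Cl2 at 0 °C comes back to the route at 39.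

2. Step 10. C–O bond formation at a bromide flanked by two methoxy groups may stall, with protodebromination taking over. The fallback sets out from 22 and 23 and replaces copper catalysis by metal-free ligand coupling at hypervalent iodine. Bromide 23 is converted by aromatic Finkelstein exchange (CuI cat., NaI, N,N'-dimethylethylenediamine, dioxane, 110 °C) into 4-iodo-3,5-dimethoxybenzaldehyde F3. Oxidation with mCPBA and TsOH in the presence of 1,3,5-trimethoxybenzene gives (4-formyl-2,6-dimethoxyphenyl)(2,4,6-trimethoxyphenyl)iodonium tosylate F4. Phenol 22 is then O-arylated with F4 (K2CO3, MeCN, 50 °C), the less electron-rich formyl-bearing aryl group being the one transferred, which comes back to the route at 24.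

3. Step 17. Cleavage of twenty alkyl ethers may stop short at the most hindered positions, and the electron-rich polyphenol may oxidise in air during chromatographic isolation. The fallback sets out from 39: after the BBr3 treatment and quench the crude polyphenol is not isolated but acetylated (Ac2O, pyridine, DMAP cat.) to the henicosaacetate of the target F5, which is stable and can be purified on silica and separated from partly dealkylated material. Deacetylation with catalytic NaOMe in degassed MeOH, followed by neutralisation with an acidic resin, comes back to the route at 40.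

**Further compounds**

F1 | step 16 | Ar3 (trimethylsilyl)ethynyl ether | COc1cc(OC)c(Oc2cc(OC)c(Oc3cc(OC)c(OC)c(OC)c3OC#C[Si](C)(C)C)c(OC)c2)c(OC)c1
F2 | step 16 | 5-(Ar3-oxy)-3-ethoxy-2-(Ar4-oxy)-6-(trimethylsilyl)phenol | COc1cc(OC)c(Oc2cc(OC)c(Oc3cc(OC)c(OC)c(OC)c3Oc3c([Si](C)(C)C)c(O)c(Oc4cc(OC)c(OC)c(OC)c4Oc4cc(OC)c(Oc5cc(OC)c(OC)c(OC)c5Oc5cc(OC)c(OC)c(OC)c5)c(OC)c4)c(OCC)c3)c(OC)c2)c(OC)c1
F3 | step 10 | 4-iodo-3,5-dimethoxybenzaldehyde | COc1cc(C=O)cc(OC)c1I
F4 | step 10 | (4-formyl-2,6-dimethoxyphenyl)(2,4,6-trimethoxyphenyl)iodonium 4-methylbenzenesulfonate | COc1cc(C=O)cc(OC)c1[I+]c1c(OC)cc(OC)cc1OC.Cc1ccc(S(=O)(=O)[O-])cc1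
F5 | step 17 | henicosaacetate of CNP0206369.0 | CC(=O)Oc1cc(OC(C)=O)c(Oc2cc(OC(C)=O)c(Oc3cc(OC(C)=O)c(OC(C)=O)c(OC(C)=O)c3Oc3cc(OC(C)=O)c(Oc4cc(OC(C)=O)c(OC(C)=O)c(OC(C)=O)c4Oc4cc(OC(C)=O)c(Oc5cc(OC(C)=O)c(OC(C)=O)c(OC(C)=O)c5Oc5cc(OC(C)=O)c(OC(C)=O)c(OC(C)=O)c5)c(OC(C)=O)c4)c(OC(C)=O)c3)c(OC(C)=O)c2)c(OC(C)=O)c1
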